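## Retrosynthetic overview

1. The last step is hydrogenolysis of three benzyl ethers. Before it, ring A of the flavanone half is the last ring to be built.
2. Ring A is a phloroglucinol ring (5-OH, 7-OMe) fused through C4a–C8a to pyranone ring C, and C4a=C8a is the enol ether double bond of a 2-aryl-2,3-dihydropyran-4-one. Cutting C4a–C5 and C8–C8a leaves that heterocycle as the dienophile and a 1,1,3-trioxygenated butadiene that already carries both oxygen substituents.
3. The dienophile bears phenylsulfinyl at C5 (future C4a). A [4+2] addition leaves this group cis to the non-acidic H-8a, so only a syn-eliminating group gives C4a=C8a without base. A halogen was weighed and set aside for this reason, and the sulfinyl group also activates the double bond.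
4. Ring C and C2 (S) come from a catalytic asymmetric hetero-Diels–Alder reaction of the flavone aldehyde with 1-methoxy-3-silyloxybutadiene. The primary silyl enol ether adduct is sulfenylated in the same flask, which keeps the electrophile away from the electron-rich arenes.
5. The flavone aldehyde comes from an SNAr diaryl ether, a crossed Claisen condensation and a cyclodehydration. Ring order: flavone pyranone ring, flavanone ring C, flavanone ring A.

Key step: step 9

Remark (assumption): the sense of induction in step 6 is assigned by analogy with simple aromatic aldehydes. It should be confirmed by the CD curve of 18, and the antipodal catalyst is equally available. Enantiomeric purity is checked by chiral HPLC and raised by recrystallisation at 12. The acetal, sulfur and ring-fusion centres of 10, 11, 13 and 16 form as mixtures, are all destroyed later, and are left undefined in the SMILES.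

## Route

Step 1
Reactants: 1 4-(benzyloxy)-3-hydroxybenzaldehyde; 2 methyl 4-fluorobenzoate
Product: 3 methyl 4-[2-(benzyloxy)-5-formylphenoxy]benzoate
Conditions: Cs2CO3, DMSO, 110 °C
Reagents that add atoms: none
Why: Nucleophilic aromatic substitution (SNAr), in which the para ester stabilises the Meisenheimer adduct, fluoride is the best leaving group, and the non-enolisable aldehyde tolerates carbonate base.

Step 2
Reactants: 3 methyl 4-[2-(benzyloxy)-5-formylphenoxy]benzoate
Product: 4 methyl 4-[2-(benzyloxy)-5-(dimethoxymethyl)phenoxy]benzoate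
Conditions: HC(OMe)3, p-TsOH·H2O (cat.), MeOH, 50 °C; Et3N quench
Reagents that add atoms: trimethyl orthoformate COC(OC)OC; methanol CO
Why: Acid-catalysed acetalisation driven by the orthoester as water scavenger masks the aldehyde against the enolate of step 4, and methanol as solvent leaves the methyl ester unchanged.

Step 3
Reactants: 5 2',4',6'-trihydroxyacetophenone
Product: 6 1-[2,4-bis(benzyloxy)-6-hydroxyphenyl]ethanone
Conditions: BnBr (2.1 equiv), K2CO3, DMF, rt → 60 °C
Reagents that add atoms: benzyl bromide BrCc1ccccc1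
Why: Williamson etherification stops after two alkylations because the remaining ortho hydroxyl is chelated to the acetyl carbonyl and is the least nucleophilic oxygen.

Step 4
Reactants: 4 methyl 4-[2-(benzyloxy)-5-(dimethoxymethyl)phenoxy]benzoate; 6 1-[2,4-bis(benzyloxy)-6-hydroxyphenyl]ethanone
Product: 7 1-[2,4-bis(benzyloxy)-6-hydroxyphenyl]-3-{4-[2-(benzyloxy)-5-(dimethoxymethyl)phenoxy]phenyl}propane-1,3-dione
Conditions: NaH (4 equiv), THF, 0 °C → reflux; AcOH quench
Reagents that add atoms: none
Why: Crossed Claisen condensation of a methyl ketone enolate with a non-enolisable ester (the intermolecular counterpart of the Baker–Venkataraman route) is driven by deprotonation of the 1,3-diketone, and the acetal and benzyl ethers are inert to base.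

Step 5
Reactants: 7 the 1,3-diketone
Product: 8 4-(benzyloxy)-3-{4-[5,7-bis(benzyloxy)-4-oxo-4H-chromen-2-yl]phenoxy}benzaldehyde
Conditions: p-TsOH·H2O (0.3 equiv), toluene, 90 °C; then THF–1 M aq HCl, rt
Reagents that add atoms: water O
Why: Acid-catalysed cyclodehydration of the o-hydroxyaryl 1,3-diketone closes the flavone pyranone ring, and the same acid then hydrolyses the dimethyl acetal to the free aldehyde.

Step 6
Reactants: 8 the flavone aldehyde; 9 (E)-1-methoxy-3-(trimethylsilyloxy)buta-1,3-diene
Product: 12 (2S)-2-{4-(benzyloxy)-3-[4-(5,7-bis(benzyloxy)-4-oxo-4H-chromen-2-yl)phenoxy]phenyl}-5-(phenylsulfanyl)-2,3-dihydro-4H-pyran-4-one, via silyl enol ether cycloadduct 10 (not isolated), via methoxy sulfanyl ketone 11 (not isolated)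
Conditions: [(S,S)-N,N'-bis(3,5-di-tert-butylsalicylidene)cyclohexane-1,2-diaminato]chromium tetrafluoroborate (5 mol %), 4 Å MS, TBME–CH2Cl2, −30 °C; PhSCl (equimolar to 9), −78 °C; TFA, CH2Cl2, 0 °C → rt
Reagents that add atoms: benzenesulfenyl chloride ClSc1ccccc1
Why: The cationic complex of trivalent chromium promotes a concerted enantioselective hetero-Diels–Alder reaction in which the diene adds to the Si face of the bound formyl group and sets C2 as (S); the silyl enol ether of 10 is far more nucleophilic than any arene in the molecule, so classical sulfenylation followed by acid-induced β-elimination of methanol places sulfur on C5 only.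

Step 7
Reactants: 12 the (S)-5-(phenylsulfanyl)dihydropyranone
Product: 13 (2S)-2-{4-(benzyloxy)-3-[4-(5,7-bis(benzyloxy)-4-oxo-4H-chromen-2-yl)phenoxy]phenyl}-5-(phenylsulfinyl)-2,3-dihydro-4H-pyran-4-one (both epimers at sulfur)
Conditions: mCPBA (1.0 equiv), CH2Cl2, −78 → −20 °C
Reagents that add atoms: mCPBA O=C(OO)c1cccc(Cl)c1
Why: Sulfide-to-sulfoxide oxidation with one equivalent of peracid is much faster than attack on the acceptor-substituted double bonds or the arenes, and it does not touch C2.

Step 8
Reactants: 14 methyl (E)-3-methoxybut-2-enoate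
Product: 15 (1Z)-1,3-dimethoxy-1-(trimethylsilyloxy)buta-1,3-diene
Conditions: LiN(iPr)2 (LDA, commercial solution), THF, −78 °C; TMSCl, −78 °C → rt; distillation
Reagents that add atoms: chlorotrimethylsilane C[Si](C)(C)Cl
Why: Kinetic γ-deprotonation of the β-methoxy enoate and O-silylation of the dienolate is the standard route to this vinylogous ketene acetal, whose ketene acetal geometry has no bearing on step 9.

Step 9
Reactants: 13 the (S)-5-(phenylsulfinyl)dihydropyranone; 15 (1Z)-1,3-dimethoxy-1-(trimethylsilyloxy)buta-1,3-diene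
Product: 18 (2S)-2-{4-(benzyloxy)-3-[4-(5,7-bis(benzyloxy)-4-oxo-4H-chromen-2-yl)phenoxy]phenyl}-5-hydroxy-7-methoxychroman-4-one, via sulfinyl cycloadduct 16 (not isolated), via dihydroarene ketal 17 (not isolated)
Conditions: 15 (4 equiv), toluene, 80 °C, sealed tube, Ar; then SiO2, CH2Cl2, rt
Reagents that add atoms: none
Why: Proposed new method: the CH2 end of 15, its most nucleophilic site, joins C6 of 13, which is made electrophilic by both the ketone and the sulfinyl group (future C8–C8a), while the ketene acetal carbon joins the sulfur-bearing C5 (future C4a–C5), in a concerted but strongly asynchronous normal-demand [4+2] cycloaddition that closes ring A as a six-membered carbocycle by suprafacial addition across the enol ether bond of ring C. This addition leaves the sulfinyl group and H-8a cis in 16, so a thermal five-centre syn elimination of benzenesulfenic acid is geometrically prepared, has H-8a as its only β-hydrogen, and gives the C4a=C8a bond of 17 without base and without breaking C8a–O1; a halogen at this position would sit cis to a non-acidic hydrogen, with neither anti-E2 nor E1cB open to it, and would become a positive-halogen donor between two carbonyl groups. The doubly allylic mixed ketal at C5 of 17 then loses methoxytrimethylsilane and the dienone enolises, so the 7-OMe and the chelated 5-OH are the two oxygen functions brought in by the diene. The closest known reactions are the cycloaddition–elimination benzannulations of 1,1-dioxygenated dienes with halo- and sulfinylquinones and with 3-activated chromones, whereas a non-benzo-fused 5-sulfinyl-2,3-dihydropyran-4-one has not been used in this way. The two ring-fusion centres of 16 are transient and no lasting stereocentre is formed, and C2 is a spectator that the neutral medium protects from enolate- or acid-induced opening of ring C. The step needs regioselectivity, secured by the matched polarisation of the two partners, and chemoselectivity over the flavone C2=C3 bond, which carries an aryl group and no second acceptor, while the s-trans enone locked in ring C cannot act as a heterodiene.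

Step 10
Reactants: 18 the (S)-tri-O-benzyl flavanone–flavone
Product: 19 (2S)-5-hydroxy-2-{4-hydroxy-3-[4-(5,7-dihydroxy-4-oxo-4H-chromen-2-yl)phenoxy]phenyl}-7-methoxychroman-4-one (CNP0145819.1)
Conditions: H2 (1 atm), 10 % Pd/C, EtOAc–MeOH, rt, stopped at full debenzylation
Reagents that add atoms: none
Why: Catalytic hydrogenolysis cleaves aryl benzyl ethers faster than it attacks the flavone double bond or the cyclic benzylic C2–O1 bond, and the neutral medium cannot epimerise C2.

## Compound list

1 | 4-(benzyloxy)-3-hydroxybenzaldehyde | O=Cc1ccc(OCc2ccccc2)c(O)c1 | starting material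
2 | methyl 4-fluorobenzoate | COC(=O)c1ccc(F)cc1 | starting material
3 | methyl 4-[2-(benzyloxy)-5-formylphenoxy]benzoate | O=Cc1ccc(OCc2ccccc2)c(Oc2ccc(C(=O)OC)cc2)c1 | intermediate
4 | methyl 4-[2-(benzyloxy)-5-(dimethoxymethyl)phenoxy]benzoate | COC(OC)c1ccc(OCc2ccccc2)c(Oc2ccc(C(=O)OC)cc2)c1 | intermediate
5 | 2',4',6'-trihydroxyacetophenone | CC(=O)c1c(O)cc(O)cc1O | starting material
6 | 1-[2,4-bis(benzyloxy)-6-hydroxyphenyl]ethanone | CC(=O)c1c(O)cc(OCc2ccccc2)cc1OCc1ccccc1 | intermediate
7 | 1-[2,4-bis(benzyloxy)-6-hydroxyphenyl]-3-{4-[2-(benzyloxy)-5-(dimethoxymethyl)phenoxy]phenyl}propane-1,3-dione | COC(OC)c1ccc(OCc2ccccc2)c(Oc2ccc(C(=O)CC(=O)c3c(O)cc(OCc4ccccc4)cc3OCc3ccccc3)cc2)c1 | intermediate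
8 | 4-(benzyloxy)-3-{4-[5,7-bis(benzyloxy)-4-oxo-4H-chromen-2-yl]phenoxy}benzaldehyde | O=Cc1ccc(OCc2ccccc2)c(Oc2ccc(-c3cc(=O)c4c(OCc5ccccc5)cc(OCc5ccccc5)cc4o3)cc2)c1 | intermediate
9 | (E)-1-methoxy-3-(trimethylsilyloxy)buta-1,3-diene | CO/C=C/C(=C)O[Si](C)(C)C | starting material
10 | (2S)-2-aryl-6-methoxy-4-(trimethylsilyloxy)-3,6-dihydro-2H-pyran (aryl as in 12; C6 undefined) | COC1O[C@H](c2ccc(OCc3ccccc3)c(Oc3ccc(-c4cc(=O)c5c(OCc6ccccc6)cc(OCc6ccccc6)cc5o4)cc3)c2)CC(O[Si](C)(C)C)=C1 | intermediate (not isolated)
11 | (2S)-2-aryl-6-methoxy-5-(phenylsulfanyl)tetrahydropyran-4-one (C5, C6 undefined) | COC1O[C@H](c2ccc(OCc3ccccc3)c(Oc3ccc(-c4cc(=O)c5c(OCc6ccccc6)cc(OCc6ccccc6)cc5o4)cc3)c2)CC(=O)C1Sc1ccccc1 | intermediate (not isolated)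
12 | (2S)-2-{4-(benzyloxy)-3-[4-(5,7-bis(benzyloxy)-4-oxo-4H-chromen-2-yl)phenoxy]phenyl}-5-(phenylsulfanyl)-2,3-dihydro-4H-pyran-4-one | C1(Sc7ccccc7)=CO[C@H](c2ccc(OCc3ccccc3)c(Oc3ccc(-c4cc(=O)c5c(OCc6ccccc6)cc(OCc6ccccc6)cc5o4)cc3)c2)CC1=O | intermediate
13 | (2S)-5-(phenylsulfinyl) analogue of 12 (sulfur undefined) | C1(S(=O)c7ccccc7)=CO[C@H](c2ccc(OCc3ccccc3)c(Oc3ccc(-c4cc(=O)c5c(OCc6ccccc6)cc(OCc6ccccc6)cc5o4)cc3)c2)CC1=O | intermediate
14 | methyl (E)-3-methoxybut-2-enoate | COC(=O)/C=C(\C)OC | starting material
15 | (1Z)-1,3-dimethoxy-1-(trimethylsilyloxy)buta-1,3-diene | C=C(OC)/C=C(/OC)O[Si](C)(C)C | intermediate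
16 | (2S)-2-aryl-5,7-dimethoxy-4a-(phenylsulfinyl)-5-(trimethylsilyloxy)-2,3,4a,5,8,8a-hexahydrochromen-4-one (sulfinyl and H-8a cis; C4a, C5, C8a, S undefined) | COC1=CC(OC)(O[Si](C)(C)C)C2(S(=O)c7ccccc7)C(C1)O[C@H](c3ccc(OCc4ccccc4)c(Oc4ccc(-c5cc(=O)c6c(OCc8ccccc8)cc(OCc8ccccc8)cc6o5)cc4)c3)CC2=O | intermediate (not isolated)
17 | (2S)-2-aryl-5,7-dimethoxy-5-(trimethylsilyloxy)-2,3,5,8-tetrahydrochromen-4-one (C5 undefined) | COC1=CC(OC)(O[Si](C)(C)C)C2=C(C1)O[C@H](c3ccc(OCc4ccccc4)c(Oc4ccc(-c5cc(=O)c6c(OCc8ccccc8)cc(OCc8ccccc8)cc6o5)cc4)c3)CC2=O | intermediate (not isolated)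
18 | (2S)-2-{4-(benzyloxy)-3-[4-(5,7-bis(benzyloxy)-4-oxo-4H-chromen-2-yl)phenoxy]phenyl}-5-hydroxy-7-methoxychroman-4-one | COc1cc(O)c2c(c1)O[C@H](c1ccc(OCc3ccccc3)c(Oc3ccc(-c4cc(=O)c5c(OCc6ccccc6)cc(OCc6ccccc6)cc5o4)cc3)c1)CC2=O | intermediate
19 | (2S)-5-hydroxy-2-{4-hydroxy-3-[4-(5,7-dihydroxy-4-oxo-4H-chromen-2-yl)phenoxy]phenyl}-7-methoxychroman-4-one | COc1cc(O)c2c(c1)O[C@H](c1ccc(O)c(Oc3ccc(-c4cc(=O)c5c(O)cc(O)cc5o4)cc3)c1)CC2=O | target

## Step count and risks

Total step count: 10. Longest linear sequence: 8 steps (1, 2, 4, 5, 6, 7, 9, 10).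

Steps most likely to fail:

**Step 9.**
- What may go wrong:
  - The push–pull double bond may react too slowly, so that the diene decomposes first.
  - The process may stop after the first C–C bond through silyl transfer, giving a Michael addition only.
  - Silicon may move to the sulfinyl oxygen.
  - Aromatisation may proceed by loss of silanol and leave a 5-methyl ether.
- Fallback by known chemistry, setting out from 8:
  - A Claisen–Schmidt condensation with purchased 2',6'-dihydroxy-4'-methoxyacetophenone (KOH, EtOH, rt) should give the (E)-2',6'-dihydroxy-4'-methoxychalcone F1.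
  - Oxa-Michael ring closure with NaOAc in refluxing EtOH should give the racemic tri-O-benzyl flavanone F2.
  - Preparative HPLC on a polysaccharide chiral phase should deliver the (S)-enantiomer, which is 18.
  - The (R)-enantiomer F3 is returned to F2 by the same NaOAc treatment, through reversible opening to F1, and is recycled.
- The route is rejoined at 18.

**Step 6.**
- What may go wrong:
  - The basic flavone carbonyl may compete for the chromium centre.
  - The p-alkoxy group deactivates the aldehyde, so turnover and facial selectivity may be poor.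
  - The silyl enol ether may be lost before it is trapped.
- Fallback, setting out from 8 and 9:
  - The stereocentre is set in the Mukaiyama aldol manifold with Ti(OiPr)4 and (S)-5,5',6,6',7,7',8,8'-octahydro-1,1'-bi-2-naphthol (toluene, 4 Å MS, 0 °C).
  - TFA-induced ring closure then gives the isolated (S)-2-aryl-2,3-dihydro-4H-pyran-4-one F4, which is recrystallised to enantiopurity.
  - The C5–S bond is then made on this vinylogous ester by addition of PhSCl (CH2Cl2, −78 → 0 °C) and elimination with Et3N.
- The route is rejoined at 12.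

**Step 10.**
- What may go wrong:
  - Over-reduction may occur by hydrogenolysis of the benzylic C2–O1 bond or by saturation of the flavone C2=C3 bond.
  - The catalyst may be poisoned by traces of sulfur carried from step 9.
- Fallback, setting out from 18: Lewis-acid dealkylation with BCl3 and pentamethylbenzene as benzyl cation trap (CH2Cl2, −78 °C, methanol quench). This spares the non-chelated 7-OMe.
- The route is rejoined at 19. No compound outside the list is made on this way (F0).

Further compounds
F1 | step 9 | (E)-3-{4-(benzyloxy)-3-[4-(5,7-bis(benzyloxy)-4-oxo-4H-chromen-2-yl)phenoxy]phenyl}-1-(2,6-dihydroxy-4-methoxyphenyl)prop-2-en-1-one | COc1cc(O)c(C(=O)/C=C/c2ccc(OCc3ccccc3)c(Oc3ccc(-c4cc(=O)c5c(OCc6ccccc6)cc(OCc6ccccc6)cc5o4)cc3)c2)c(O)c1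
F2 | step 9 | racemic 2-{4-(benzyloxy)-3-[4-(5,7-bis(benzyloxy)-4-oxo-4H-chromen-2-yl)phenoxy]phenyl}-5-hydroxy-7-methoxychroman-4-one | COc1cc(O)c2c(c1)OC(c1ccc(OCc3ccccc3)c(Oc3ccc(-c4cc(=O)c5c(OCc6ccccc6)cc(OCc6ccccc6)cc5o4)cc3)c1)CC2=O
F3 | step 9 | (2R)-enantiomer of 18 | COc1cc(O)c2c(c1)O[C@@H](c1ccc(OCc3ccccc3)c(Oc3ccc(-c4cc(=O)c5c(OCc6ccccc6)cc(OCc6ccccc6)cc5o4)cc3)c1)CC2=O
F4 | step 6 | (2S)-2-{4-(benzyloxy)-3-[4-(5,7-bis(benzyloxy)-4-oxo-4H-chromen-2-yl)phenoxy]phenyl}-2,3-dihydro-4H-pyran-4-one | C1=CO[C@H](c2ccc(OCc3ccccc3)c(Oc3ccc(-c4cc(=O)c5c(OCc6ccccc6)cc(OCc6ccccc6)cc5o4)cc3)c2)CC1=O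
F0 | step 10 | none | none
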